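## The problem

Dielsianone 19 is an achiral 2H-chromene in which a 2,2-dimethylpyran (O1, C2, C3=C4) is fused to benzene ring A (C4a, C5, C6, C7, C8, C8a). Ring A carries a free hydroxyl at C5, a 4-methoxyphenyl 1,2-diketone at C6, a methoxy group at C8 and the pyran oxygen at C8a, so that only C7 keeps a hydrogen. As there is no stereocentre, nothing can be relayed from centre to centre and the task is purely regiochemical: three ring oxygens have to be told apart (one free, one methylated, one built into the pyran), and the diketone has to sit ortho to the free hydroxyl and meta to the methoxy group. Substitution on a preformed 1,2,4-trioxygenated benzene does not give this placement reliably, because several positions are activated at once. Two groups limit what can be done late: the 1,2-diketone is open to benzilic acid rearrangement with hydroxide, to condensation with 1,2-diamines and to hemiketal formation with the ortho hydroxyl, and the electron-rich C3=C4 alkene of the chromene tolerates neither oxidants nor strong acid. The feature that opens the structure is the oxygen pattern of ring A, in which C8a–O and C8–OMe are neighbours and C5–OH lies para to C8–OMe. This is the pattern delivered when a 4-alkenyl-4-alkoxycyclobutenone made from a semisquarate is ring-expanded: the alkoxy carbon becomes C8a, the carbon that accepted the nucleophile becomes C8, the remaining carbonyl becomes C5–OH, the lone ring C–H becomes C4a, and the two alkene carbons become C7 and C6, so that whatever stands at the alkene terminus arrives at C6.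

## Retrosynthesis

**Pyran ring (19 to 16 and 17).** Cutting C4–C4a and O1–C2 of 19 leads to the resorcinol diketone 16 and prenal 17. This cut comes last because the chromene alkene would not survive the oxidation that creates the diketone. At this stage the regiochemistry is also locked from two sides: C4a is the only free ring position flanked by two hydroxyls, and the C5 hydroxyl is held in a hydrogen bond to the C6 carbonyl, so the C8a oxygen should close the ring. Compound 16 is simpler by one ring and five carbons. The forward reaction must condense the enal at carbon and close through oxygen without harming the diketone, which excludes hydroxide and diamine catalysts.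

**Free hydroxyls (16 to 15).** Cutting the two O–isopropyl bonds leads to the bis(isopropyl) ether 15. The C8a ether is inherited from the squarate ester. The C5 ether is chosen to be the same group, so that one Lewis-acid dealkylation frees both oxygens while the two methyl ethers stay. A methyl or benzyl group at C5 would need a separate step or conditions that endanger C8–OMe. The forward step must discriminate secondary alkyl from methyl ethers.

**Diketone (15 to 14 to 13).** The two C=O bonds are exchanged for the C=C bond of the E-stilbene 13, by way of diol 14. The neighbouring option, attaching an arylglyoxylyl unit to a finished ring A by acylation or metalation at C6, requires substitution on a crowded ring with several activated positions. In the stilbene the two carbons are already bonded to C6 when ring A forms. Compound 13 has one alkene and only ether groups. The forward steps are a syn dihydroxylation and an oxidation of both benzylic carbinols that must not cleave the C–C bond.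

**Phenol cap (13 to 12).** Cutting the C5 O–isopropyl bond gives the free phenol 12. The cap is needed because an ortho-hydroxystilbene is a poor substrate for osmylation and for the oxidation that follows. The forward step is a routine alkylation.

**Ring A (12 to 9).** Cutting the C5–C6 bond (retro-6π through dienone 11) gives the dienylketene 10. Reconnecting the ketene carbon to the methoxy-bearing carbon (retro-4π) gives the cyclobutenone 9. This cut is preferred over any aromatic substitution because the positions of all ring A substituents are read directly from the four-membered ring. Compound 9 has a cyclobutenone in place of the benzene ring and is made from two pieces. The forward reaction needs only heat, but the methoxy group must rotate outward as the ring opens.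

**Cyclobutenone (9 to 3 and 6).** Compound 9 is cut at the bond between its quaternary carbon and the dienyl chain and at the O–methyl bond. This leads to semisquarate 3, dienyllithium 7 (through alkoxide 8) and a methyl electrophile. Of the two carbonyls of 3, the one beside the alkoxy carbon is a plain strained ketone and the other is a vinylogous ester. The nucleophile must take the former; this choice, not the electrocyclic step, fixes the substitution pattern. Methylating the alkoxide before ring expansion distinguishes C8–OMe from C5–OH at no extra step and removes a hydroxyl that could add to the ketene.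

**Building blocks (3 to 1; 7 to 6 to 4 and 5).** Semisquarate 3 comes from diisopropyl squarate 1 by monoreduction to 2 and acid-induced loss of one alkoxy group. Dienyllithium 7 comes from iodide 6 by halogen–lithium exchange. Iodide 6 comes from (E)-4-methoxycinnamaldehyde 4 and iodoform 5 by one-carbon iodo-olefination. The carbon of 5 becomes C7, the aldehyde carbon of 4 becomes C6, and the alkene carbons of 4 become the diketone. Compounds 1, 4, 5 and 17 are commercial.

## Roads not taken

**Alternative 1:** Both aryl–carbonyl bonds of the diketone are cut, so that the last intermediate is 1-[8-methoxy-5-(methoxymethoxy)-2,2-dimethyl-2H-chromen-6-yl]-2-(4-methoxyphenyl)ethane-1,2-dione A1.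

- **Forward key step:** the chromene 8-methoxy-5-(methoxymethoxy)-2,2-dimethyl-2H-chromene A2 is lithiated at C6 with n-butyllithium A3 under direction of the C5 acetal oxygen. The metalated carbon adds to one amide carbonyl of 1,4-dimethylpiperazine-2,3-dione A4 and 4-methoxyphenylmagnesium bromide A5 adds to the other; an acid quench then releases A1. No ring is closed.
- **Merits:** two C–C bonds form in one flask, the pyran and all oxygens are in place beforehand, and the diketone never has to be produced by oxidation. Only acetal cleavage separates A1 from 19.
- **Weak points:** A2 must be made first, most directly from 4-methoxybenzene-1,3-diol A6 by chromene annulation. On A6 that annulation has two nucleophilic ring positions and two hydroxyls to choose from, with no chelating acyl group to distinguish them. In the metalation with A3, C7 (ortho to methoxy) and the vinylic C4–H (peri to the acetal) compete with C6. The one-pot double addition to A4 needs the first tetrahedral adduct to persist until the Grignard reagent A5 has added.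
- **Comparison:** in step count this road is better. If A2 can be made in three or four steps, the whole synthesis is several steps shorter than the nine proposed here. The chosen plan sets against this that every substituent position of ring A is fixed by construction, so no step depends on a competition between directing groups or between two hydroxyls.

**Alternative 2:** Ring A is cut at C8–C7 and C5–C6, a Diels–Alder disconnection, and the product of the key step is 1-[2,4-dihydroxy-5-methoxy-3-(3-methylbut-2-enyl)phenyl]-2-(4-methoxyphenyl)ethane-1,2-dione A7.

- **Forward key step:** the diene (E)-1,1-dimethoxy-3-(3-methylbut-2-enyl)-2,4-bis(trimethylsilyloxy)buta-1,3-diene A8, drawn here as the bis(trimethylsilyl) ether, adds to the ketal-masked ynone 1,1-dimethoxy-1-(4-methoxyphenyl)but-3-yn-2-one A9. Expulsion of one methoxy group aromatises the adduct, and acidic work-up unmasks the hydroxyls and the diketone to give A7.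
- **Merits:** convergent, and the diketone arrives at its final oxidation level. The chosen plan needs steps 6 and 7 for that, so on this point Alternative 2 is better.
- **Weak points:** A8 is a densely oxygenated ketene acetal that is hydrolytically fragile and must itself be built from a prenylated β-ketoaldehyde equivalent. Regiochemistry rests on matching the polarisation of two push–pull partners. The terminal ynone A9 is prone to conjugate addition and oligomerisation. A7 still needs an oxidative cyclisation of the prenyl group onto the C8a oxygen, with the C5 hydroxyl also ortho to it and an electron-rich ring exposed to the oxidant.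
- **Comparison:** overall length is similar. The chosen plan offers stable, isolable intermediates from a commercial squarate and a one-step, non-oxidative pyran closure.

**Alternative 3:** Only the pyran ring is cut, at C4–C3 and C2–O1, and the product of the key step is racemic 1-(5-hydroxy-4,8-dimethoxy-2,2-dimethylchroman-6-yl)-2-(4-methoxyphenyl)ethane-1,2-dione A10.

- **Forward key step:** the aldehyde 2,6-dihydroxy-3-methoxy-5-[2-(4-methoxyphenyl)-2-oxoacetyl]benzaldehyde A11 is converted by trimethyl orthoformate A13 and the catalyst Sc(OTf)3 A14 into a 4-methoxy ortho-quinone methide in its oxocarbenium form, which 2-methylpropene A12 captures to give A10.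
- **Merits:** the gem-dimethyl carbon comes from a cheap feedstock. The polarity of the cycloaddition places the quaternary carbon on oxygen without ambiguity. The conditions are milder than a hot amine condensation, which is kinder to the diketone; on this point it is better than step 9 of the chosen plan.
- **Weak points:** it solves only the easier half of the problem. A11 still has to be made by another strategy, with ring A, the diketone and an extra formyl group in place. Either flanking hydroxyl could form the quinone methide. The Lewis acid A14 can bind the diketone, and A13 could ketalise it. A10 needs a further elimination of its C4 methoxy group to give the C3=C4 alkene, and A12 is a gas.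
- **Comparison:** the chosen plan makes the same ring from 16 in one operation with prenal 17, without formylation and without a separate elimination.

Key step: step 4

Remark on stereochemistry: every stereocentre met on the way (in 2, 8, 9, 11 and 14) is formed racemic and is erased before the target, which has none; each SMILES shows one enantiomer.

## Route

Step 1
Reactants: 1 diisopropyl squarate (3,4-diisopropoxycyclobut-3-ene-1,2-dione)
Product: 3 3-isopropoxycyclobut-3-ene-1,2-dione (isopropyl semisquarate), via hydroxycyclobutenone 2 (not isolated)
Conditions: LiAlH(OtBu)3, THF, −20 → 0 °C; aq. HCl quench; then conc. HCl (cat.), CH2Cl2, rt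
Reagents that add atoms: none
Why: The bulky hydride LiAlH(OtBu)3 reduces one carbonyl of the squarate (1,2-reduction) and should stop at hydroxycyclobutenone 2; acid then ionises the allylic hydroxyl, the hydroxyl returns at the other, alkoxy-bearing terminus of the allyl cation (net 1,3-transposition without net uptake of water) and the resulting hemiketal loses propan-2-ol, which unveils the second carbonyl.

Step 2
Reactants: 4 (E)-4-methoxycinnamaldehyde; 5 iodoform
Product: 6 (1E,3E)-1-iodo-4-(4-methoxyphenyl)buta-1,3-diene
Conditions: CrCl2 (6 equiv), THF, 0 °C → rt
Reagents that add atoms: none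
Why: Takai olefination: the geminal dichromium species formed from CHI3 and divalent chromium adds to the aldehyde and eliminates to the E iodoalkene; the existing E alkene is not touched, so the (1E,3E) diene should result.

Step 3
Reactants: 6 (1E,3E)-1-iodo-4-(4-methoxyphenyl)buta-1,3-diene; 3 3-isopropoxycyclobut-3-ene-1,2-dione
Product: 9 (±)-3-isopropoxy-4-methoxy-4-[(1E,3E)-4-(4-methoxyphenyl)buta-1,3-dienyl]cyclobut-2-en-1-one, via dienyllithium 7 (not isolated), via lithium alkoxide 8 (not isolated)
Conditions: t-BuLi (2 equiv), Et2O, −78 °C; add to 3 in THF, −78 °C; MeOTf (3 equiv), −78 → 0 °C; chromatography on Et3N-deactivated silica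
Reagents that add atoms: methyl trifluoromethanesulfonate, COS(=O)(=O)C(F)(F)F
Why: Iodine–lithium exchange retains the alkene geometry; the dienyllithium adds 1,2 to the more electrophilic carbonyl of 3, the one beside the alkoxy carbon and outside the vinylogous ester, and the tertiary lithium alkoxide is O-methylated by MeOTf (alkoxide alkylation). The quaternary centre forms racemic and is destroyed in step 4.

Step 4
Reactants: 9 (±)-3-isopropoxy-4-methoxy-4-[(1E,3E)-4-(4-methoxyphenyl)buta-1,3-dienyl]cyclobut-2-en-1-one
Product: 12 (E)-5-isopropoxy-4-methoxy-2-[2-(4-methoxyphenyl)ethenyl]phenol, via dienylketene 10 (not isolated), via cyclohexadienone 11 (not isolated)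
Conditions: toluene (degassed, 0.01 M), 110 °C
Reagents that add atoms: none
Why: Heating opens the strained ring by conrotatory 4π electrocyclic cleavage of the bond between the carbonyl carbon and the quaternary carbon, giving dienylketene 10; the methoxy donor takes the outward position (torquoselectivity), which places the dienyl arm inward, cis to the ketene. The ketene C=C, the adjacent enol-ether alkene and the first alkene of the arm then close by thermal disrotatory 6π electrocyclisation, joining the ketene carbon (chromene C5) to the distal carbon of that alkene (C6) and closing ring A as the six-membered carbocycle of dienone 11. Tautomerisation of the C6 hydrogen to oxygen aromatises 11 to phenol 12 and removes the only sp3 centre formed, so no stereocentre needs control. The closest known reaction type is the Moore rearrangement of squarate-derived 4-alkenyl-4-alkoxycyclobutenones to hydroquinone monoethers. The step needs torquoselectivity, which the methoxy group on the quaternary carbon secures. It needs 6π closure in preference to 8π closure, which the E geometry of the first alkene secures by holding the styryl terminus away from the ketene. It needs ring closure to outrun intermolecular ketene capture, which dilution and the methyl cap secure, the cap also removing the hydroxyl that could lactonise onto the ketene. The substitution pattern of ring A is not decided here but by the site of addition in step 3.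

Step 5
Reactants: 12 (E)-5-isopropoxy-4-methoxy-2-[2-(4-methoxyphenyl)ethenyl]phenol
Product: 13 (E)-1,5-diisopropoxy-2-methoxy-4-[2-(4-methoxyphenyl)ethenyl]benzene
Conditions: 2-bromopropane, K2CO3, DMF, 60 °C
Reagents that add atoms: 2-bromopropane, CC(C)Br
Why: Williamson ether synthesis on the phenoxide; the same isopropyl group as at C8a is chosen so that one later operation removes both.

Step 6
Reactants: 13 (E)-1,5-diisopropoxy-2-methoxy-4-[2-(4-methoxyphenyl)ethenyl]benzene
Product: 14 (1R*,2R*)-1-(2,4-diisopropoxy-5-methoxyphenyl)-2-(4-methoxyphenyl)ethane-1,2-diol (racemic)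
Conditions: OsO4 (2 mol %), N-methylmorpholine N-oxide, acetone/H2O, rt
Reagents that add atoms: osmium tetroxide (catalytic oxygen carrier), O=[Os](=O)(=O)=O; N-methylmorpholine N-oxide, C[N+]1([O-])CCOCC1; water, O
Why: Upjohn dihydroxylation of the only alkene; suprafacial [3+2] addition of OsO4 to the E-alkene gives the racemic threo diol, whose two stereocentres are erased in step 7.

Step 7
Reactants: 14 (1R*,2R*)-1-(2,4-diisopropoxy-5-methoxyphenyl)-2-(4-methoxyphenyl)ethane-1,2-diol
Product: 15 1-(2,4-diisopropoxy-5-methoxyphenyl)-2-(4-methoxyphenyl)ethane-1,2-dione
Conditions: (COCl)2, DMSO, CH2Cl2, −78 °C; Et3N, −78 °C → rt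
Reagents that add atoms: none
Why: Double Swern oxidation; activated DMSO oxidises each benzylic carbinol through its alkoxysulfonium ylide and does not cleave the central C–C bond as glycol-cleaving oxidants would.

Step 8
Reactants: 15 1-(2,4-diisopropoxy-5-methoxyphenyl)-2-(4-methoxyphenyl)ethane-1,2-dione
Product: 16 1-(2,4-dihydroxy-5-methoxyphenyl)-2-(4-methoxyphenyl)ethane-1,2-dione
Conditions: BCl3 (3.5 equiv), CH2Cl2, −78 → 0 °C; aq. work-up
Reagents that add atoms: none
Why: Lewis-acid dealkylation: BCl3 complexes the ether oxygens and the secondary isopropyl groups leave as 2-chloropropane, the C5 ether being further activated by chelation to the C6 carbonyl; methyl aryl ethers that are not ortho to a carbonyl should not be cleaved at this temperature.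

Step 9
Reactants: 16 1-(2,4-dihydroxy-5-methoxyphenyl)-2-(4-methoxyphenyl)ethane-1,2-dione; 17 prenal (3-methylbut-2-enal)
Product: 19 dielsianone, 1-(5-hydroxy-8-methoxy-2,2-dimethyl-2H-chromen-6-yl)-2-(4-methoxyphenyl)ethane-1,2-dione, via ortho-quinone methide 18 (not isolated)
Conditions: pyridine, 120 °C (sealed tube)
Reagents that add atoms: none
Why: Base-mediated chromenylation of an acylresorcinol: Knoevenagel-type condensation of the enal at C4a, the only free position between two hydroxyls, gives quinone methide 18, which closes by oxa-6π electrocyclisation. The C5 hydroxyl stays hydrogen-bonded to the C6 carbonyl, so the C8a oxygen should become O1.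

## Compound list

1 | diisopropyl squarate (3,4-diisopropoxycyclobut-3-ene-1,2-dione) | CC(C)OC1=C(OC(C)C)C(=O)C1=O | starting material
2 | (±)-4-hydroxy-2,3-diisopropoxycyclobut-2-en-1-one | CC(C)OC1=C(OC(C)C)[C@H](O)C1=O | intermediate (not isolated)
3 | 3-isopropoxycyclobut-3-ene-1,2-dione (isopropyl semisquarate) | O=C1C=C(OC(C)C)C1=O | intermediate
4 | (E)-4-methoxycinnamaldehyde | COc1ccc(/C=C/C=O)cc1 | starting material
5 | iodoform (triiodomethane) | C(I)(I)I | starting material
6 | (1E,3E)-1-iodo-4-(4-methoxyphenyl)buta-1,3-diene | I/C=C/C=C/c1ccc(OC)cc1 | intermediate
7 | [(1E,3E)-4-(4-methoxyphenyl)buta-1,3-dienyl]lithium | [Li]/C=C/C=C/c1ccc(OC)cc1 | intermediate (not isolated)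
8 | lithium (±)-2-isopropoxy-1-[(1E,3E)-4-(4-methoxyphenyl)buta-1,3-dienyl]-4-oxocyclobut-2-en-1-olate | O=C1C=C(OC(C)C)[C@@]1([O-])/C=C/C=C/c1ccc(OC)cc1.[Li+] | intermediate (not isolated)
9 | (±)-3-isopropoxy-4-methoxy-4-[(1E,3E)-4-(4-methoxyphenyl)buta-1,3-dienyl]cyclobut-2-en-1-one | O=C1C=C(OC(C)C)[C@@]1(OC)/C=C/C=C/c1ccc(OC)cc1 | intermediate
10 | (3Z,5E,7E)-3-isopropoxy-4-methoxy-8-(4-methoxyphenyl)octa-1,3,5,7-tetraen-1-one (dienylketene) | O=C=C/C(OC(C)C)=C(OC)\C=C\C=C\c1ccc(OC)cc1 | intermediate (not isolated)
11 | (±)-3-isopropoxy-4-methoxy-6-[(E)-2-(4-methoxyphenyl)ethenyl]cyclohexa-2,4-dien-1-one | O=C1C=C(OC(C)C)C(OC)=C[C@@H]1/C=C/c1ccc(OC)cc1 | intermediate (not isolated)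
12 | (E)-5-isopropoxy-4-methoxy-2-[2-(4-methoxyphenyl)ethenyl]phenol | COc1ccc(/C=C/c2cc(OC)c(OC(C)C)cc2O)cc1 | intermediate
13 | (E)-1,5-diisopropoxy-2-methoxy-4-[2-(4-methoxyphenyl)ethenyl]benzene | COc1ccc(/C=C/c2cc(OC)c(OC(C)C)cc2OC(C)C)cc1 | intermediate
14 | (1R*,2R*)-1-(2,4-diisopropoxy-5-methoxyphenyl)-2-(4-methoxyphenyl)ethane-1,2-diol (racemic) | O[C@H](c1ccc(OC)cc1)[C@H](O)c1cc(OC)c(OC(C)C)cc1OC(C)C | intermediate
15 | 1-(2,4-diisopropoxy-5-methoxyphenyl)-2-(4-methoxyphenyl)ethane-1,2-dione | COc1ccc(C(=O)C(=O)c2cc(OC)c(OC(C)C)cc2OC(C)C)cc1 | intermediate
16 | 1-(2,4-dihydroxy-5-methoxyphenyl)-2-(4-methoxyphenyl)ethane-1,2-dione | COc1ccc(C(=O)C(=O)c2cc(OC)c(O)cc2O)cc1 | intermediate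
17 | prenal (3-methylbut-2-enal) | CC(C)=CC=O | starting material
18 | 1-[(3Z)-2-hydroxy-5-methoxy-3-(3-methylbut-2-en-1-ylidene)-4-oxocyclohexa-1,5-dien-1-yl]-2-(4-methoxyphenyl)ethane-1,2-dione (ortho-quinone methide) | COC1=CC(C(=O)C(=O)c2ccc(OC)cc2)=C(O)/C(=C/C=C(C)C)C1=O | intermediate (not isolated)
19 | dielsianone, 1-(5-hydroxy-8-methoxy-2,2-dimethyl-2H-chromen-6-yl)-2-(4-methoxyphenyl)ethane-1,2-dione | COc1ccc(C(=O)C(=O)c2cc(OC)c3c(c2O)C=CC(C)(C)O3)cc1 | target

## Step count and risk

Total step count: 9. Longest linear sequence: 8 steps (steps 1 and 3 to 9 from diisopropyl squarate; equally steps 2 and 3 to 9 from 4-methoxycinnamaldehyde).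

**Step 4 (key step).**
- What may go wrong: the ketene carbon carries only a hydrogen on its neighbour and is unhindered, so intermolecular capture by the phenol being formed, or ketene dimerisation, can compete with ring closure. A methoxy group is also a weaker outward-rotating donor than a hydroxyl or silyloxy group, so partial inward rotation would give a ketene that cannot close and slowly decomposes.
- Fallback: set out from lithium alkoxide 8, made as in step 3, and trap it with TBSOTf to give (±)-4-(tert-butyldimethylsilyloxy)-3-isopropoxy-4-[(1E,3E)-4-(4-methoxyphenyl)buta-1,3-dienyl]cyclobut-2-en-1-one F1. Silyloxy is the bulkiest and best-established outward-rotating group for this ring expansion. Thermolysis in toluene should give (E)-4-(tert-butyldimethylsilyloxy)-5-isopropoxy-2-[2-(4-methoxyphenyl)ethenyl]phenol F2. Isopropylation of the free hydroxyl (2-iodopropane, K2CO3, acetone) gives (E)-tert-butyl-[2,4-diisopropoxy-5-[2-(4-methoxyphenyl)ethenyl]phenoxy]dimethylsilane F3. Desilylation with tetrabutylammonium fluoride in the presence of MeI methylates the liberated phenoxide and returns to the route at 13. The C8 methyl group is thus installed after ring formation instead of before it.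

**Step 3.**
- What may go wrong: O-methylation of the hindered tertiary lithium alkoxide may be slower than its fragmentation as the mixture warms, LiI can consume the triflate, and some addition at the vinylogous ester carbonyl would give a regioisomeric adduct.
- Fallback: set out from 6 and 3, run the addition as before, but quench with aq. NH4Cl and isolate the alcohol (±)-4-hydroxy-3-isopropoxy-4-[(1E,3E)-4-(4-methoxyphenyl)buta-1,3-dienyl]cyclobut-2-en-1-one F4. This also allows a regioisomeric adduct to be removed. Methylate it under neutral conditions with MeI and Ag2O in MeCN, returning to the route at 9.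

**Step 9.**
- What may go wrong: condensation on the acyl-deactivated ring may be slow at a temperature the diketone tolerates, closure through the C5 oxygen would give the isomeric chromene, and prenal self-condenses in hot base.
- Fallback: set out from 16 and alkylate the non-chelated, more acidic C8a hydroxyl with 3-chloro-3-methylbut-1-yne (K2CO3, KI, CuI cat., acetone) to give 1-[2-hydroxy-5-methoxy-4-(2-methylbut-3-yn-2-yloxy)phenyl]-2-(4-methoxyphenyl)ethane-1,2-dione F5. Heating in N,N-diethylaniline induces the aryl propargyl Claisen rearrangement to C4a, the only free ortho position, followed by [1,5]-hydrogen shift and oxa-6π closure, returning to the route at 19. The oxygen that becomes O1 is chosen in the alkylation and no base touches the diketone in the ring-forming step.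

**Step 7.**
- What may go wrong: the electron-rich benzylic diol may fragment at the central C–C bond, or activated DMSO may substitute the trialkoxy ring (methylthiomethylation or chlorination).
- Fallback: set out from stilbene 13 and oxidise the alkene directly to the diketone with I2 in DMSO at about 150 °C (Kornblum-type oxidation of the iodine adduct), returning to the route at 15 and bypassing diol 14. This fallback makes no new compound, which is recorded as F0 in the block below.

## Further compounds

F1 | step 4 | (±)-4-(tert-butyldimethylsilyloxy)-3-isopropoxy-4-[(1E,3E)-4-(4-methoxyphenyl)buta-1,3-dienyl]cyclobut-2-en-1-one | O=C1C=C(OC(C)C)[C@@]1(O[Si](C)(C)C(C)(C)C)/C=C/C=C/c1ccc(OC)cc1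
F2 | step 4 | (E)-4-(tert-butyldimethylsilyloxy)-5-isopropoxy-2-[2-(4-methoxyphenyl)ethenyl]phenol | COc1ccc(/C=C/c2cc(O[Si](C)(C)C(C)(C)C)c(OC(C)C)cc2O)cc1
F3 | step 4 | (E)-tert-butyl-[2,4-diisopropoxy-5-[2-(4-methoxyphenyl)ethenyl]phenoxy]dimethylsilane | COc1ccc(/C=C/c2cc(O[Si](C)(C)C(C)(C)C)c(OC(C)C)cc2OC(C)C)cc1
F4 | step 3 | (±)-4-hydroxy-3-isopropoxy-4-[(1E,3E)-4-(4-methoxyphenyl)buta-1,3-dienyl]cyclobut-2-en-1-one | O=C1C=C(OC(C)C)[C@@]1(O)/C=C/C=C/c1ccc(OC)cc1
F5 | step 9 | 1-[2-hydroxy-5-methoxy-4-(2-methylbut-3-yn-2-yloxy)phenyl]-2-(4-methoxyphenyl)ethane-1,2-dione | COc1ccc(C(=O)C(=O)c2cc(OC)c(OC(C)(C)C#C)cc2O)cc1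
F0 | step 7 | none | none
A1 | alternative 1 | 1-[8-methoxy-5-(methoxymethoxy)-2,2-dimethyl-2H-chromen-6-yl]-2-(4-methoxyphenyl)ethane-1,2-dione | COCOc1c(C(=O)C(=O)c2ccc(OC)cc2)cc(OC)c2c1C=CC(C)(C)O2
A2 | alternative 1 | 8-methoxy-5-(methoxymethoxy)-2,2-dimethyl-2H-chromene | COCOc1ccc(OC)c2c1C=CC(C)(C)O2
A3 | alternative 1 | n-butyllithium | [Li]CCCC
A4 | alternative 1 | 1,4-dimethylpiperazine-2,3-dione | CN1CCN(C)C(=O)C1=O
A5 | alternative 1 | 4-methoxyphenylmagnesium bromide | COc1ccc([Mg]Br)cc1
A6 | alternative 1 | 4-methoxybenzene-1,3-diol | COc1ccc(O)cc1O
A7 | alternative 2 | 1-[2,4-dihydroxy-5-methoxy-3-(3-methylbut-2-enyl)phenyl]-2-(4-methoxyphenyl)ethane-1,2-dione | COc1ccc(C(=O)C(=O)c2cc(OC)c(O)c(CC=C(C)C)c2O)cc1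
A8 | alternative 2 | (E)-1,1-dimethoxy-3-(3-methylbut-2-enyl)-2,4-bis(trimethylsilyloxy)buta-1,3-diene | COC(OC)=C(O[Si](C)(C)C)/C(CC=C(C)C)=C/O[Si](C)(C)C
A9 | alternative 2 | 1,1-dimethoxy-1-(4-methoxyphenyl)but-3-yn-2-one | C#CC(=O)C(OC)(OC)c1ccc(OC)cc1
A10 | alternative 3 | 1-(5-hydroxy-4,8-dimethoxy-2,2-dimethylchroman-6-yl)-2-(4-methoxyphenyl)ethane-1,2-dione (racemic, one enantiomer drawn) | COc1ccc(C(=O)C(=O)c2cc(OC)c3c(c2O)[C@@H](OC)CC(C)(C)O3)cc1
A11 | alternative 3 | 2,6-dihydroxy-3-methoxy-5-[2-(4-methoxyphenyl)-2-oxoacetyl]benzaldehyde | COc1ccc(C(=O)C(=O)c2cc(OC)c(O)c(C=O)c2O)cc1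
A12 | alternative 3 | 2-methylpropene (isobutene) | CC(C)=C
A13 | alternative 3 | trimethyl orthoformate | COC(OC)OC
A14 | alternative 3 | scandium tris(trifluoromethanesulfonate), Sc(OTf)3 | [Sc+3].[O-]S(=O)(=O)C(F)(F)F.[O-]S(=O)(=O)C(F)(F)F.[O-]S(=O)(=O)C(F)(F)F
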